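## Retrosynthetic overview

- The target is methyl gyrophorate, an achiral tridepside: ring A (free orsellinoyl) is esterified to O4 of ring B (middle), and ring B is esterified to O4 of ring C (methyl orsellinate).
- Feature used: ring B (C1 carboxyl, C2–O, C4–O, C6–CH3) is the dehydrogenated form of a 6-methyl-2,4-dioxocyclohexane-1-carboxylate. In that form O4 is the open end of the vinylogous acid, O2 sits beside the C1 ester, and C1/C2 form a β-keto ester.
- Disconnections, last bond first: the ring A–O4(ring B) ester by mixed-anhydride acylation, then arene B back to dihydro ring B. Next comes the ring B–O4(ring C) ester, from an acylketene released by a tert-butyl β-keto ester. Last are the C1–C6 (Michael) and C3–C4 (Dieckmann) bonds of ring B.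
- Only ring B is built (step 1) and it is aromatised in step 4, after the first depside bond is in place. Rings A and C both come from commercial methyl orsellinate.

Key step: step 1

Remark: all partly saturated ring B compounds are racemic. The SMILES show one enantiomer of the trans series, and both centres vanish on aromatisation. Ring B is numbered as in the final benzoate throughout.

## Route

Step 1
Reactants: 1 tert-butyl acetoacetate; 2 ethyl (E)-crotonate
Product: 5 rac-trans-tert-butyl 6-methyl-2,4-dioxocyclohexane-1-carboxylate, via Michael adduct 3 (not isolated), via potassium enolate 4 (not isolated)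
Conditions: KOtBu (1.1 equiv), tBuOH, rt then reflux; cold 1 M HCl to pH 3, 0 °C
Reagents that add atoms: none
Why: The potassium enolate of 1 adds through its C2 carbon to the β-carbon of 2 (Michael addition, C1–C6 bond) to give 3; proton exchange then places the enolate on the acetyl methyl carbon, which attacks the ethyl ester with loss of ethoxide (Dieckmann condensation, C3–C4 bond). The closest known reaction type is the alkoxide-mediated Michael–Dieckmann annulation of methyl or ethyl acetoacetate with crotonates to give dihydroorsellinates. Ring B closes in a 6-(enolendo)-exo-trig mode, since the enolate C2=C3 bond lies inside the new ring; this is allowed for six-membered rings, and every other enolate/ester pairing in 3 would give a four-membered ring. No reagent controls the new centres C1 and C6: C1 is a β-keto ester carbon that equilibrates to the trans diequatorial arrangement relative to the C6 methyl group, the material is racemic, and step 4 removes both centres. The step needs C- rather than O-addition, closure through the methyl enolate, and an intact tert-butyl ester. All steps before the final deprotonation to the vinylogous carboxylate 4 are reversible, which funnels the mixture to one product, and the bulky ester does not exchange with tert-butoxide or with the liberated ethoxide.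

Step 2
Reactants: 5 rac-trans-tert-butyl 6-methyl-2,4-dioxocyclohexane-1-carboxylate
Product: 6 rac-trans-tert-butyl 4-(benzyloxy)-6-methyl-2-oxocyclohex-3-ene-1-carboxylate
Conditions: BnOH (1.0 equiv), PPh3, DIAD, THF, 0 °C to rt
Reagents that add atoms: benzyl alcohol, OCc1ccccc1
Why: Mitsunobu etherification: the C2/C4 vinylogous acid of 5, far more acidic than C1–H, protonates the PPh3/DIAD betaine, and its ambident anion should be benzylated on oxygen at O4 because O2 is shielded by the neighbouring C1 tert-butyl ester, under cold neutral conditions that spare the acid- and heat-sensitive β-keto ester.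

Step 3
Reactants: 6 rac-trans-tert-butyl 4-(benzyloxy)-6-methyl-2-oxocyclohex-3-ene-1-carboxylate; 7 methyl orsellinate (methyl 2,4-dihydroxy-6-methylbenzoate)
Product: 9 rac-trans-3-hydroxy-4-(methoxycarbonyl)-5-methylphenyl 4-(benzyloxy)-6-methyl-2-oxocyclohex-3-ene-1-carboxylate, via acylketene 8 (not isolated)
Conditions: toluene, 110 °C, slow distillation of tBuOH/toluene
Reagents that add atoms: none
Why: Thermal acyl transfer through an acylketene (transacetoacetylation type): the C1=C2 enol of the tert-butyl β-keto ester expels tBuOH in a unimolecular six-centre step, the α-oxoketene 8 is trapped by the C4–OH of 7 (the only phenol not hydrogen-bonded to the ester carbonyl), distilling off tBuOH pulls the exchange to the aryl ester without acid, base or coupling agent at the hindered C1 carbonyl, and C1 settles trans to the C6 methyl group by enolisation.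

Step 4
Reactants: 9 rac-trans-3-hydroxy-4-(methoxycarbonyl)-5-methylphenyl 4-(benzyloxy)-6-methyl-2-oxocyclohex-3-ene-1-carboxylate
Product: 10 methyl 4-O-benzyllecanorate (3-hydroxy-4-(methoxycarbonyl)-5-methylphenyl 4-(benzyloxy)-2-hydroxy-6-methylbenzoate)
Conditions: DDQ (1.1 equiv), 1,4-dioxane, rt to 60 °C
Reagents that add atoms: none
Why: Quinone dehydrogenation: DDQ should abstract the C6 hydride from the dienol tautomer (C1=C2(OH)–C3=C4(OBn)) to give a cation stabilised by both O2 and O4, loss of a C5 proton then gives arene B and removes both stereocentres, and the mild temperature keeps the aryl β-keto ester from reverting to the ketene.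

Step 5
Reactants: 10 methyl 4-O-benzyllecanorate
Product: 11 methyl lecanorate (3-hydroxy-4-(methoxycarbonyl)-5-methylphenyl 2,4-dihydroxy-6-methylbenzoate)
Conditions: H2 (1 atm), 10% Pd/C, EtOAc, rt
Reagents that add atoms: none
Why: Catalytic hydrogenolysis of the aryl benzyl ether frees the ring B C4–OH, and the depside and methyl esters are inert in a non-nucleophilic solvent.

Step 6
Reactants: 7 methyl orsellinate
Product: 13 methyl 2,4-bis(benzyloxy)-6-methylbenzoate, via monobenzyl ether 12 (not isolated)
Conditions: BnBr (2.5 equiv), K2CO3 (3 equiv), DMF, 60 °C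
Reagents that add atoms: benzyl bromide, BrCc1ccccc1
Why: Williamson etherification: the free C4 phenol reacts first to give 12, and the chelated C2 phenol follows with excess bromide and warming in a dipolar aprotic solvent.

Step 7
Reactants: 13 methyl 2,4-bis(benzyloxy)-6-methylbenzoate
Product: 15 2,4-bis(benzyloxy)-6-methylbenzoic acid, via potassium carboxylate 14 (not isolated)
Conditions: KOH, DMSO/H2O, 100 °C; cold 1 M HCl
Reagents that add atoms: potassium hydroxide, [K+].[OH-]
Why: Saponification of the di-ortho-substituted benzoate needs poorly solvated hydroxide in aqueous DMSO, the benzyl ethers are inert to base, and cold acidification avoids decarboxylation of the electron-rich acid.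

Step 8
Reactants: 11 methyl lecanorate; 15 2,4-bis(benzyloxy)-6-methylbenzoic acid
Product: 17 methyl 2,4-di-O-benzylgyrophorate (ring A oxygens benzylated), via mixed anhydride 16 (not isolated)
Conditions: (CF3CO)2O, toluene, 0 °C to rt; aq. NaHCO3 work-up
Reagents that add atoms: none
Why: Mixed-anhydride esterification (trifluoroacetic anhydride depside coupling): the hindered electron-rich acid 15 forms the aroyl trifluoroacetate 16, which transfers its aroyl group to the ring B C4–OH of 11, the only phenol of three not held in a hydrogen bond to an ortho ester carbonyl, and any aryl trifluoroacetate is cleaved in the bicarbonate wash.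

Step 9
Reactants: 17 methyl 2,4-di-O-benzylgyrophorate
Product: 18 methyl gyrophorate (target, CNP0212402.0)
Conditions: H2 (1 atm), 10% Pd/C, EtOAc/THF, rt
Reagents that add atoms: none
Why: Hydrogenolysis removes both ring A benzyl ethers under neutral conditions, and leaving out alcohol solvents prevents alcoholysis of the two depside esters.

## Compound list

1 | tert-butyl acetoacetate | CC(=O)CC(=O)OC(C)(C)C | starting material
2 | ethyl (E)-crotonate | C/C=C/C(=O)OCC | starting material
3 | 1-tert-butyl 5-ethyl 2-acetyl-3-methylpentanedioate (racemic; C2 labile, epimer leading to trans 5 drawn; not isolated) | C[C@@H]([C@@H](C(C)=O)C(=O)OC(C)(C)C)CC(=O)OCC | intermediate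
4 | potassium enolate of 5, charge shared by O2 and O4 (racemic; not isolated) | C[C@@H]1CC([O-])=CC(=O)[C@H]1C(=O)OC(C)(C)C.[K+] | intermediate
5 | rac-trans-tert-butyl 6-methyl-2,4-dioxocyclohexane-1-carboxylate (largely enolised across C2–C4) | C[C@@H]1CC(=O)CC(=O)[C@H]1C(=O)OC(C)(C)C | intermediate
6 | rac-trans-tert-butyl 4-(benzyloxy)-6-methyl-2-oxocyclohex-3-ene-1-carboxylate | C[C@@H]1CC(OCc2ccccc2)=CC(=O)[C@H]1C(=O)OC(C)(C)C | intermediate
7 | methyl orsellinate (methyl 2,4-dihydroxy-6-methylbenzoate) | COC(=O)c1c(C)cc(O)cc1O | starting material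
8 | 3-(benzyloxy)-5-methyl-6-(oxomethylidene)cyclohex-2-en-1-one, acylketene (racemic; not isolated) | C[C@@H]1CC(OCc2ccccc2)=CC(=O)C1=C=O | intermediate
9 | rac-trans-3-hydroxy-4-(methoxycarbonyl)-5-methylphenyl 4-(benzyloxy)-6-methyl-2-oxocyclohex-3-ene-1-carboxylate | C[C@@H]1CC(OCc2ccccc2)=CC(=O)[C@H]1C(=O)Oc1cc(C)c(C(=O)OC)c(O)c1 | intermediate
10 | methyl 4-O-benzyllecanorate | COC(=O)c1c(C)cc(OC(=O)c2c(C)cc(OCc3ccccc3)cc2O)cc1O | intermediate
11 | methyl lecanorate | COC(=O)c1c(C)cc(OC(=O)c2c(C)cc(O)cc2O)cc1O | intermediate
12 | methyl 4-(benzyloxy)-2-hydroxy-6-methylbenzoate (not isolated) | COC(=O)c1c(C)cc(OCc2ccccc2)cc1O | intermediate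
13 | methyl 2,4-bis(benzyloxy)-6-methylbenzoate | COC(=O)c1c(C)cc(OCc2ccccc2)cc1OCc1ccccc1 | intermediate
14 | potassium 2,4-bis(benzyloxy)-6-methylbenzoate (not isolated) | Cc1cc(OCc2ccccc2)cc(OCc2ccccc2)c1C(=O)[O-].[K+] | intermediate
15 | 2,4-bis(benzyloxy)-6-methylbenzoic acid | Cc1cc(OCc2ccccc2)cc(OCc2ccccc2)c1C(=O)O | intermediate
16 | 2,4-bis(benzyloxy)-6-methylbenzoic trifluoroacetic anhydride (not isolated) | Cc1cc(OCc2ccccc2)cc(OCc2ccccc2)c1C(=O)OC(=O)C(F)(F)F | intermediate
17 | methyl 2,4-di-O-benzylgyrophorate (benzyl ethers on ring A) | COC(=O)c1c(C)cc(OC(=O)c2c(C)cc(OC(=O)c3c(C)cc(OCc4ccccc4)cc3OCc3ccccc3)cc2O)cc1O | intermediate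
18 | methyl gyrophorate | COC(=O)c1c(C)cc(OC(=O)c2c(C)cc(OC(=O)c3c(C)cc(O)cc3O)cc2O)cc1O | target

## Step count and risks

Total step count: 9. Longest linear sequence: 7 (steps 1, 2, 3, 4, 5, 8, 9); steps 6 and 7 form the ring A branch.

**Risk at step 3.**
- What may go wrong: ketene release may be slow because the C2 carbonyl of 6 is part of a vinylogous ester. The ketene may dimerise, traces of water may lead to loss of the carboxyl carbon, or acyl transfer may reach the chelated phenol.
- Fallback: it sets out from 6 and forms the depside bond on an already aromatic ring B.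
- DDQ dehydrogenation of 6 should give tert-butyl 4-(benzyloxy)-2-hydroxy-6-methylbenzoate F1. CF3CO2H in CH2Cl2 at 0 °C cleaves the ester to 4-(benzyloxy)-2-hydroxy-6-methylbenzoic acid F2.
- (CF3CO)2O in toluene converts F2 into its aroyl trifluoroacetate F3, which acylates the C4–OH of 7. The route is rejoined at 10, so steps 3 and 4 are both replaced.

**Risk at step 4.**
- What may go wrong: hydride abstraction may stall if enolisation towards C1 is slow. The oxidant may remove the benzyl group oxidatively or attack the free phenol ring.
- Fallback: it sets out from 9 and replaces hydride abstraction by α-functionalisation and elimination.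
- PhSeCl and pyridine in CH2Cl2 at 0 °C should selenenylate the β-keto ester carbon C1 on the face opposite the C6 methyl group. This gives the C1 phenylselenide F4, in which Se is cis to C6–H.
- 30% H2O2 at 0 °C gives the selenoxide F5, which undergoes syn elimination towards C6–H to the cross-conjugated dienone F6. This keto tautomer shifts a C5 hydrogen to O2, and the route is rejoined at 10.

**Risk at step 2.**
- What may go wrong: O4, O2 and C3 of the ambident anion compete for the benzyl electrophile, and product 6 may be alkylated a second time.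
- Fallback: it sets out from 5 and removes the regiochemical question by passing through a symmetrical dione.
- CF3CO2H in CH2Cl2 cleaves the ester to 6-methyl-2,4-dioxocyclohexane-1-carboxylic acid F7, which loses CO2 on warming to give 5-methylcyclohexane-1,3-dione F8.
- Acid-catalysed etherification (BnOH, TsOH, toluene, Dean–Stark) can then give only 3-(benzyloxy)-5-methylcyclohex-2-en-1-one F9.
- Kinetic α′-deprotonation of the Stork–Danheiser type (LDA, 2.2 equiv, THF, −78 °C) gives the cross-conjugated lithium enolate F10. C-acylation with Boc2O places the tert-butyl ester next to the methyl-bearing carbon, and the route is rejoined at 6.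

## Further compounds

F1 | step 3 | tert-butyl 4-(benzyloxy)-2-hydroxy-6-methylbenzoate | Cc1cc(OCc2ccccc2)cc(O)c1C(=O)OC(C)(C)C
F2 | step 3 | 4-(benzyloxy)-2-hydroxy-6-methylbenzoic acid | Cc1cc(OCc2ccccc2)cc(O)c1C(=O)O
F3 | step 3 | 4-(benzyloxy)-2-hydroxy-6-methylbenzoic trifluoroacetic anhydride | Cc1cc(OCc2ccccc2)cc(O)c1C(=O)OC(=O)C(F)(F)F
F4 | step 4 | 3-hydroxy-4-(methoxycarbonyl)-5-methylphenyl 4-(benzyloxy)-6-methyl-2-oxo-1-(phenylselanyl)cyclohex-3-ene-1-carboxylate (racemic, Se trans to the C6 methyl group) | C[C@@H]1CC(OCc2ccccc2)=CC(=O)[C@]1([Se]c1ccccc1)C(=O)Oc1cc(C)c(C(=O)OC)c(O)c1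
F5 | step 4 | selenoxide of F4 (configuration at Se undefined) | C[C@@H]1CC(OCc2ccccc2)=CC(=O)[C@]1([Se](=O)c1ccccc1)C(=O)Oc1cc(C)c(C(=O)OC)c(O)c1
F6 | step 4 | 3-hydroxy-4-(methoxycarbonyl)-5-methylphenyl 4-(benzyloxy)-2-methyl-6-oxocyclohexa-1,4-diene-1-carboxylate (keto tautomer of 10) | CC1=C(C(=O)Oc2cc(C)c(C(=O)OC)c(O)c2)C(=O)C=C(OCc2ccccc2)C1
F7 | step 2 | rac-trans-6-methyl-2,4-dioxocyclohexane-1-carboxylic acid | C[C@@H]1CC(=O)CC(=O)[C@H]1C(=O)O
F8 | step 2 | 5-methylcyclohexane-1,3-dione | CC1CC(=O)CC(=O)C1
F9 | step 2 | 3-(benzyloxy)-5-methylcyclohex-2-en-1-one (racemic) | C[C@@H]1CC(OCc2ccccc2)=CC(=O)C1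
F10 | step 2 | lithium 3-(benzyloxy)-5-methylcyclohexa-1,3-dien-1-olate, the α′-enolate of F9 (racemic) | C[C@@H]1CC(OCc2ccccc2)=CC([O-])=C1.[Li+]
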